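A direct plan would assemble the linear dienyl ether A1 from three preformed rings, oxidise its propargylic alcohol to the ynone, and let a macrocyclising Diels–Alder reaction with dehydrogenation create ring B and the 18-membered ring together (ketone A2). Demethylation to A3 and an asymmetric transfer hydrogenation would finish it. Its weakest steps would be three.
- The cycloaddition that closes the macrocycle would have to outrun ynone polymerisation across a long, flexible tether, and would have no close precedent.
- The palladium-catalysed making of the aryloxydiene would meet a second propargylic site in the same molecule.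
- The last reduction of the unprotected, enolisable triphenol ketone would set the only stereocentre at the very end, with catechol binding to the metal and only modest aryl/benzyl discrimination.

The route rests on the CH(OH)–CH2 bridge between ring B (para to its ether oxygen) and ring C (ortho to its ether oxygen): a 1,2-diarylethanol, the exact product pattern of a conjunctive cross-coupling. Both bridge carbons are cut out and come from vinyllithium. The precursor is a linear chain of rings B, A, D and C that ends in a boronic ester on ring B and a triflate on ring C. One palladium-catalysed operation (1,2-metallate shift, then reductive elimination) makes both aryl–carbon bonds, closes the 18-membered ring and sets the (S)-centre under ligand control. No arene is built de novo, no macrocyclic ketone is reduced, and benzyl ethers let hydrogenolysis replace Lewis-acid demethylation.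

Key step: step 9

Assumption: the (Rp,Rp) antipode of the ferrocenyl diphosphine is taken as the one that leads to the (S)-boronic ester; if the facial sense should prove opposite, its (Sp,Sp) mirror image would be used with nothing else changed.

Step 1
Reactants: 1 2-fluoro-3-hydroxybenzaldehyde; 2 3-bromophenol
Product: 4 3-(benzyloxy)-2-(3-bromophenoxy)benzaldehyde, via 3-(benzyloxy)-2-fluorobenzaldehyde 3 (not isolated)
Conditions: BnBr (1.0 equiv), K2CO3 (1.1 equiv), DMF, rt; then 2 (1.1 equiv), K2CO3 (1.5 equiv), 110 °C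
Reagents that add atoms: benzyl bromide, BrCc1ccccc1
Why: Williamson O-benzylation followed in the same flask by nucleophilic aromatic substitution (SNAr), in which the ortho-formyl group activates the C–F bond towards 3-bromophenoxide once the deactivating phenoxide of 1 has been capped, while the unactivated C–Br bond stays intact.

Step 2
Reactants: 4 3-(benzyloxy)-2-(3-bromophenoxy)benzaldehyde
Product: 6 3-(benzyloxy)-2-(3-bromophenoxy)phenol, via aryl formate 5 (not isolated)
Conditions: mCPBA (1.5 equiv), CH2Cl2, 0 °C → rt; then 2 M NaOH, MeOH, rt; aq. HCl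
Reagents that add atoms: meta-chloroperoxybenzoic acid, OOC(=O)c1cccc(Cl)c1
Why: Baeyer–Villiger (Dakin-type) oxidation, in which the electron-rich aryl group with its ortho-aryloxy donor migrates in preference to hydride and the formate is then saponified, so that the aldehyde that activated the SNAr becomes the phenol that will carry the triflate.

Step 3
Reactants: 7 3-bromo-4,5-dihydroxybenzaldehyde
Product: 8 3,4-bis(benzyloxy)-5-bromobenzaldehyde
Conditions: BnBr (2.4 equiv), K2CO3 (3 equiv), DMF, 60 °C
Reagents that add atoms: benzyl bromide, BrCc1ccccc1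
Why: Double Williamson etherification of the catechol, which masks both ring A hydroxyls as benzyl ethers that should survive every later base, borane and organolithium and leave by hydrogenolysis at the end.

Step 4
Reactants: 8 3,4-bis(benzyloxy)-5-bromobenzaldehyde; 9 4-chlorophenol
Product: 10 3,4-bis(benzyloxy)-5-(4-chlorophenoxy)benzaldehyde
Conditions: CuI (10 mol %), picolinic acid (20 mol %), K3PO4 (2 equiv), DMSO, 100 °C
Reagents that add atoms: none
Why: Ullmann-type copper-catalysed C–O coupling, in which the picolinate ligand allows coupling at the aryl bromide flanked by a benzyloxy group while the C–Cl bond of 9 is inert to copper and is kept as the later boron site.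

Step 5
Reactants: 10 3,4-bis(benzyloxy)-5-(4-chlorophenoxy)benzaldehyde
Product: 11 1,2-bis(benzyloxy)-3-(4-chlorophenoxy)-5-ethenylbenzene
Conditions: MePPh3Br (1.3 equiv), KOtBu (1.25 equiv), THF, 0 °C → rt
Reagents that add atoms: methyltriphenylphosphonium bromide, C[P+](c1ccccc1)(c1ccccc1)c1ccccc1.[Br-]
Why: Wittig methylenation of the non-enolisable aldehyde, which supplies the two carbons of the ring A–ring D bridge as a styrene.

Step 6
Reactants: 11 1,2-bis(benzyloxy)-3-(4-chlorophenoxy)-5-ethenylbenzene; 6 3-(benzyloxy)-2-(3-bromophenoxy)phenol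
Product: 13 3-(benzyloxy)-2-(3-{2-[3,4-bis(benzyloxy)-5-(4-chlorophenoxy)phenyl]ethyl}phenoxy)phenol, via B-alkyl-9-BBN adduct 12 (not isolated)
Conditions: 9-BBN-H (1.2 equiv), THF, 0 °C → rt; then 3 M aq. K3PO4, 6 (0.9 equiv), Pd(dppf)Cl2 (5 mol %), DMF, 60 °C
Reagents that add atoms: none
Why: Anti-Markovnikov hydroboration followed by B-alkyl Suzuki–Miyaura coupling, in which palladium inserts only into the C–Br bond of 6 (the electron-rich C–Cl bond is inert to this catalyst at 60 °C) and the phenol rides through as its phenoxide.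

Step 7
Reactants: 13 3-(benzyloxy)-2-(3-{2-[3,4-bis(benzyloxy)-5-(4-chlorophenoxy)phenyl]ethyl}phenoxy)phenol
Product: 14 3-(benzyloxy)-2-[3-(2-{3,4-bis(benzyloxy)-5-[4-(4,4,5,5-tetramethyl-1,3,2-dioxaborolan-2-yl)phenoxy]phenyl}ethyl)phenoxy]phenol
Conditions: B2pin2 (1.5 equiv), Pd2(dba)3 (2 mol %), XPhos (8 mol %), KOAc (3 equiv), 1,4-dioxane, 100 °C
Reagents that add atoms: bis(pinacolato)diboron, CC1(C)OB(OC1(C)C)B1OC(C)(C)C(C)(C)O1
Why: Miyaura borylation of the aryl chloride, for which the bulky biaryl phosphine enables oxidative addition at the electron-rich C–Cl bond while the weak base KOAc leaves the free phenol out of the catalytic cycle.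

Step 8
Reactants: 14 3-(benzyloxy)-2-[3-(2-{3,4-bis(benzyloxy)-5-[4-(4,4,5,5-tetramethyl-1,3,2-dioxaborolan-2-yl)phenoxy]phenyl}ethyl)phenoxy]phenol
Product: 15 3-(benzyloxy)-2-[3-(2-{3,4-bis(benzyloxy)-5-[4-(4,4,5,5-tetramethyl-1,3,2-dioxaborolan-2-yl)phenoxy]phenyl}ethyl)phenoxy]phenyl trifluoromethanesulfonate
Conditions: PhNTf2 (1.2 equiv), Et3N (2 equiv), DMAP (10 mol %), CH2Cl2, rt
Reagents that add atoms: N-phenylbis(trifluoromethanesulfonimide), O=S(=O)(N(c1ccccc1)S(=O)(=O)C(F)(F)F)C(F)(F)F
Why: O-Sulfonylation of the phenol with a mild triflyl-transfer reagent, which leaves the pinacol boronic ester untouched and puts the electrophile on the ring C carbon that will carry the CH2 group.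

Step 9
Reactants: 15 3-(benzyloxy)-2-[3-(2-{3,4-bis(benzyloxy)-5-[4-(4,4,5,5-tetramethyl-1,3,2-dioxaborolan-2-yl)phenoxy]phenyl}ethyl)phenoxy]phenyl trifluoromethanesulfonate
Product: 18 tri-O-benzyl ether of the (S)-carbinol (benzyl on both ring A oxygens and on the ring C oxygen; macrocycle closed), via vinyl boronate ate complex 16 (not isolated), via macrocyclic boronic ester 17 (not isolated)
Conditions: halide-free vinyllithium (1.05 equiv), THF, −78 °C → rt; then added over 10 h to Pd(OAc)2 (5 mol %), (Rp,Rp)-MandyPhos [1,1′-bis{bis(4-methoxy-3,5-dimethylphenyl)phosphino}-2,2′-bis{(S)-α-(dimethylamino)benzyl}ferrocene] (6 mol %), THF (final 2 mM), 60 °C; then 3 M NaOH, 30% H2O2, 0 °C → rt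
Reagents that add atoms: vinyllithium, [Li]C=C; hydrogen peroxide, OO
Why: Proposed new method: vinyllithium adds to the boronic ester to give ate complex 16; zerovalent palladium inserts into the ring C C–OTf bond, the cationic aryl palladium binds the vinyl group of the same molecule and triggers a 1,2-shift of ring B from boron to the α-carbon anti to the metal, and reductive elimination joins the β-carbon to ring C. The closest known reaction type is the intermolecular palladium-catalysed enantioselective conjunctive cross-coupling of vinylboron ate complexes with aryl triflates, which gives 1,2-diarylethyl boronic esters of this substitution pattern. The 18-membered ring is closed at the ring C–CH2 bond by reductive elimination from a 19-membered palladacycle, which arises when the metallate shift contracts a 20-membered π-complex and makes the ring B–CH bond, so no small or strained ring has to form. The carbinol centre is set by the ferrocenyl diphosphine, which selects the face of the vinyl group that binds palladium, and the stereoretentive peroxide oxidation of the C–B bond hands the configuration on to the (S)-alcohol. The step needs ring closure to beat oligomerisation, which slow addition at 2 mM should secure, and the metallate shift to beat direct Suzuki-type transmetallation, which the halide-free triflate and the bidentate ligand favour; 15 carries no second alkene, halide or acidic proton to divert either reagent.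

Step 10
Reactants: 18 tri-O-benzyl ether of the (S)-carbinol
Product: 19 CNP0356934.1, the (S)-carbinol with three free phenols
Conditions: H2 (1 atm), Pd/C (10 wt %), EtOAc/MeOH, rt, stopped as soon as the benzyl ethers are consumed; handled under argon
Reagents that add atoms: none
Why: Hydrogenolysis of the three aryl benzyl ethers under neutral conditions, where O-benzyl cleavage is much faster than loss of the secondary benzylic hydroxyl, so the (S)-centre should be carried over unchanged.

Compound list
1 | 2-fluoro-3-hydroxybenzaldehyde | O=Cc1cccc(O)c1F | starting material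
2 | 3-bromophenol | Oc1cccc(Br)c1 | starting material
3 | 3-(benzyloxy)-2-fluorobenzaldehyde | O=Cc1cccc(OCc2ccccc2)c1F | intermediate
4 | 3-(benzyloxy)-2-(3-bromophenoxy)benzaldehyde | O=Cc1cccc(OCc2ccccc2)c1Oc1cccc(Br)c1 | intermediate
5 | 3-(benzyloxy)-2-(3-bromophenoxy)phenyl formate | O=COc1cccc(OCc2ccccc2)c1Oc1cccc(Br)c1 | intermediate
6 | 3-(benzyloxy)-2-(3-bromophenoxy)phenol | Oc1cccc(OCc2ccccc2)c1Oc1cccc(Br)c1 | intermediate
7 | 3-bromo-4,5-dihydroxybenzaldehyde | O=Cc1cc(O)c(O)c(Br)c1 | starting material
8 | 3,4-bis(benzyloxy)-5-bromobenzaldehyde | O=Cc1cc(OCc2ccccc2)c(OCc2ccccc2)c(Br)c1 | intermediate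
9 | 4-chlorophenol | Oc1ccc(Cl)cc1 | starting material
10 | 3,4-bis(benzyloxy)-5-(4-chlorophenoxy)benzaldehyde | O=Cc1cc(OCc2ccccc2)c(OCc2ccccc2)c(Oc2ccc(Cl)cc2)c1 | intermediate
11 | 1,2-bis(benzyloxy)-3-(4-chlorophenoxy)-5-ethenylbenzene | C=Cc1cc(OCc2ccccc2)c(OCc2ccccc2)c(Oc2ccc(Cl)cc2)c1 | intermediate
12 | 9-{2-[3,4-bis(benzyloxy)-5-(4-chlorophenoxy)phenyl]ethyl}-9-borabicyclo[3.3.1]nonane | Clc1ccc(Oc2cc(CCB3C4CCCC3CCC4)cc(OCc3ccccc3)c2OCc2ccccc2)cc1 | intermediate
13 | 3-(benzyloxy)-2-(3-{2-[3,4-bis(benzyloxy)-5-(4-chlorophenoxy)phenyl]ethyl}phenoxy)phenol | Oc1cccc(OCc2ccccc2)c1Oc1cccc(CCc2cc(OCc3ccccc3)c(OCc3ccccc3)c(Oc3ccc(Cl)cc3)c2)c1 | intermediate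
14 | 3-(benzyloxy)-2-[3-(2-{3,4-bis(benzyloxy)-5-[4-(4,4,5,5-tetramethyl-1,3,2-dioxaborolan-2-yl)phenoxy]phenyl}ethyl)phenoxy]phenol | Oc1cccc(OCc2ccccc2)c1Oc1cccc(CCc2cc(OCc3ccccc3)c(OCc3ccccc3)c(Oc3ccc(cc3)B3OC(C)(C)C(C)(C)O3)c2)c1 | intermediate
15 | aryl triflate of 14 (triflate on ring C, pinacol boronic ester on ring B) | FC(F)(F)S(=O)(=O)Oc1cccc(OCc2ccccc2)c1Oc1cccc(CCc2cc(OCc3ccccc3)c(OCc3ccccc3)c(Oc3ccc(cc3)B3OC(C)(C)C(C)(C)O3)c2)c1 | intermediate
16 | lithium ate complex of 15 (vinyl group and ring B on tetracoordinate pinacolato boron) | [Li+].C=C[B-]1(OC(C)(C)C(C)(C)O1)c1ccc(cc1)Oc1cc(CCc2cccc(Oc3c(OCc4ccccc4)cccc3OS(=O)(=O)C(F)(F)F)c2)cc(OCc2ccccc2)c1OCc1ccccc1 | intermediate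
17 | macrocyclic (S)-benzylic pinacol boronic ester (target skeleton with Bpin in place of the carbinol OH and benzyl on the three phenolic oxygens) | c3ccccc3COc1cc2cc(c1OCc3ccccc3)Oc1ccc(cc1)[C@@H](B3OC(C)(C)C(C)(C)O3)Cc1cccc(OCc3ccccc3)c1Oc1cccc(c1)CC2 | intermediate
18 | tri-O-benzyl ether of the (S)-carbinol | c3ccccc3COc1cc2cc(c1OCc3ccccc3)Oc1ccc(cc1)[C@@H](O)Cc1cccc(OCc3ccccc3)c1Oc1cccc(c1)CC2 | intermediate
19 | CNP0356934.1, (S)-benzylic carbinol | Oc1cc2cc(c1O)Oc1ccc(cc1)[C@@H](O)Cc1cccc(O)c1Oc1cccc(c1)CC2 | target

Total step count: 10. Longest linear sequence: 8 steps (steps 3 to 10, from 7).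

Steps most likely to fail

Step 9. Ring closure may lose to intermolecular coupling at the stage of alkene binding, the ate complex may hand its vinyl or aryl group directly to palladium instead of undergoing the metallate shift, or the long tether may erode the facial selectivity. The fallback would run the conjunctive coupling in its established bimolecular form and close the ring afterwards at the ring A–ring D bridge by ring-closing metathesis; it sets out from 11 and 6.
- Miyaura borylation of 11 (B2pin2, Pd2(dba)3, XPhos, KOAc) would give 2-{4-[2,3-bis(benzyloxy)-5-ethenylphenoxy]phenyl}-4,4,5,5-tetramethyl-1,3,2-dioxaborolane F1.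
- Suzuki–Miyaura vinylation of 6 (potassium vinyltrifluoroborate, Pd(dppf)Cl2, Cs2CO3, THF/H2O) would give 3-(benzyloxy)-2-(3-ethenylphenoxy)phenol F2, and PhNTf2/Et3N would turn it into 3-(benzyloxy)-2-(3-ethenylphenoxy)phenyl trifluoromethanesulfonate F3.
- F1 and vinyllithium would give the lithium vinyl ate complex of F1 F4, which with F3, Pd(OAc)2 and the same ferrocenyl diphosphine at ordinary concentration would give the acyclic (S)-benzylic pinacol boronic ester with two styrene ends F5.
- NaOH/H2O2 would oxidise it to (1S)-1-{4-[2,3-bis(benzyloxy)-5-ethenylphenoxy]phenyl}-2-[3-(benzyloxy)-2-(3-ethenylphenoxy)phenyl]ethan-1-ol F6.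
- Second-generation Grubbs catalyst at high dilution would close the tri-O-benzyl macrocyclic (S)-carbinol with a CH=CH bridge between rings A and D F7.
- H2 over Pd/C would saturate that bridge and remove the benzyl groups in one operation, so that the fallback comes back to the route at 19.

Step 10. Hydrogenolysis may go on from the benzyl ethers to the benzylic C–O bond of the para-aryloxybenzylic carbinol, which would erase the stereocentre. The fallback would remove the benzyl groups while the carbinol carbon still carries boron; it sets out from 17, isolated by leaving out the oxidative work-up of step 9. H2 over Pd/C, which does not cleave a C–B bond, would give the macrocyclic (S)-benzylic pinacol boronic ester with three free phenols F8. Trimethylamine N-oxide in THF would then oxidise the C–B bond with retention under neutral conditions that spare the catechol, and the fallback comes back to the route at 19.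

Step 4. Oxidative addition and ligand exchange at the electron-rich aryl bromide next to a benzyloxy group may be slow, so that conversion stalls and hydrodebromination takes over. The fallback would invert the polarity of ring A and make the ether by oxidative Chan–Lam–Evans coupling; it sets out from 8. Miyaura borylation (B2pin2, Pd(dppf)Cl2, KOAc, 1,4-dioxane, 80 °C) would give 3,4-bis(benzyloxy)-5-(4,4,5,5-tetramethyl-1,3,2-dioxaborolan-2-yl)benzaldehyde F9. Cu(OAc)2, B(OH)3 and 4 Å MS in MeCN under air with 9 would then give 10, where the fallback comes back to the route.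

Further compounds
F1 | step 9 | 2-{4-[2,3-bis(benzyloxy)-5-ethenylphenoxy]phenyl}-4,4,5,5-tetramethyl-1,3,2-dioxaborolane | C=Cc1cc(OCc2ccccc2)c(OCc2ccccc2)c(Oc2ccc(cc2)B2OC(C)(C)C(C)(C)O2)c1
F2 | step 9 | 3-(benzyloxy)-2-(3-ethenylphenoxy)phenol | Oc1cccc(OCc2ccccc2)c1Oc1cccc(C=C)c1
F3 | step 9 | 3-(benzyloxy)-2-(3-ethenylphenoxy)phenyl trifluoromethanesulfonate | FC(F)(F)S(=O)(=O)Oc1cccc(OCc2ccccc2)c1Oc1cccc(C=C)c1
F4 | step 9 | lithium vinyl ate complex of F1 | [Li+].C=C[B-]1(OC(C)(C)C(C)(C)O1)c1ccc(cc1)Oc1cc(C=C)cc(OCc2ccccc2)c1OCc1ccccc1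
F5 | step 9 | acyclic (S)-benzylic pinacol boronic ester with two styrene ends | C=Cc1cc(OCc2ccccc2)c(OCc2ccccc2)c(c1)Oc1ccc(cc1)[C@@H](B1OC(C)(C)C(C)(C)O1)Cc1cccc(OCc2ccccc2)c1Oc1cccc(C=C)c1
F6 | step 9 | (1S)-1-{4-[2,3-bis(benzyloxy)-5-ethenylphenoxy]phenyl}-2-[3-(benzyloxy)-2-(3-ethenylphenoxy)phenyl]ethan-1-ol | C=Cc1cc(OCc2ccccc2)c(OCc2ccccc2)c(c1)Oc1ccc(cc1)[C@@H](O)Cc1cccc(OCc2ccccc2)c1Oc1cccc(C=C)c1
F7 | step 9 | tri-O-benzyl macrocyclic (S)-carbinol with a CH=CH bridge between rings A and D (E/Z mixture) | c3ccccc3COc1cc2cc(c1OCc3ccccc3)Oc1ccc(cc1)[C@@H](O)Cc1cccc(OCc3ccccc3)c1Oc1cccc(c1)C=C2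
F8 | step 10 | macrocyclic (S)-benzylic pinacol boronic ester with three free phenols | Oc1cc2cc(c1O)Oc1ccc(cc1)[C@@H](B3OC(C)(C)C(C)(C)O3)Cc1cccc(O)c1Oc1cccc(c1)CC2
F9 | step 4 | 3,4-bis(benzyloxy)-5-(4,4,5,5-tetramethyl-1,3,2-dioxaborolan-2-yl)benzaldehyde | O=Cc1cc(OCc2ccccc2)c(OCc2ccccc2)c(c1)B1OC(C)(C)C(C)(C)O1
A1 | direct plan | rac-1-{2-[3-(2-{3-(buta-1,3-dien-2-yloxy)-4,5-dimethoxyphenyl}ethyl)phenoxy]-3-methoxyphenyl}but-3-yn-2-ol | C=CC(=C)Oc1cc(CCc2cccc(Oc3c(CC(O)C#C)cccc3OC)c2)cc(OC)c1OC
A2 | direct plan | macrocyclic aryl benzyl ketone tri-O-methyl ether | COc1cc2cc(c1OC)Oc1ccc(cc1)C(=O)Cc1cccc(OC)c1Oc1cccc(c1)CC2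
A3 | direct plan | macrocyclic triphenol ketone | Oc1cc2cc(c1O)Oc1ccc(cc1)C(=O)Cc1cccc(O)c1Oc1cccc(c1)CC2
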